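The constants are those of an exercise; the rest is arithmetic.

Early in each flask below, watch how much coupling partner the starting material has met so far.

| setting | south-east | north-west | north-east | north |
|---|---|---|---|---|
| starting material | 0.20 mM | 0.20 mM | 0.20 mM | 0.20 mM (fed, over 30 s) |
| coupling partner | 0.160 mM (fed, over 30 s) | 0.160 mM (fed, over 30 s) | 0.160 mM | 0.160 mM |
| time | 40 s | 40 s | 40 s | 40 s |
| remark | the addition at 20 °C, then warmed to 40 °C; the feed brings no volume worth counting | all else is in the flask from the start; the feed brings no volume worth counting | everything together at the start | all else is in the flask from the start; the feed brings no volume worth counting |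
| temperature |  | 40 °C | 40 °C | 40 °C |

- the flask that comes out highest in amount of bis adduct, in percent of the starting material charged, or "all alike" when all lie within 1.5 percentage points (south-east / north-west / north-east / north / all alike)
- bis adduct at the end, in percent of the starting material charged, south-east
- bis adduct at the end, in percent of the starting material charged, north-west
- bis adduct at the end, in percent of the starting material charged, north-east
- bis adduct at the end, in percent of the starting material charged, north

- in percentages every species weighs as the starting material in it: one idle adduct counts as two
- for bis adduct the crystals and idle adduct are counted in
- as a solid, counted per litre of solution: crystals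
- the list of constants is for 40 °C, to be carried to other temperatures by the activation energies and enthalpies
- in an amount of bis adduct, one idle adduct counts as one bis adduct

    coupling partner + first product → bis adduct (k1 = 210 /M/s, Ea1 = 41.0 kJ/mol)
    crystals ⇌ bis adduct, rate k2*(cs2 - [bis adduct]) while solid is left; crystals form when [bis adduct] > cs2 (cs2 = 0.059 mM, k2 = 1.4 /s)
    coupling partner + bis adduct → tris adduct (k3 = 230 /M/s, Ea3 = 45.0 kJ/mol)
    starting material + coupling partner → first product (k4 = 120 /M/s, Ea4 = 40.0 kJ/mol)
    starting material + bis adduct ⇌ idle adduct, settled at all times (K5 = 4800 /M, ΔH5 = −56.0 kJ/mol)
    bis adduct ⇌ isomer of the product (K6 = 0.12, k6 = 0.18 /s, Ea6 = 80.0 kJ/mol, ΔH6 = 35.0 kJ/mol)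
    (constants at 40 °C)

Take over the bench with this reckoning of mine, in fractions of the charge. In north-east, the partner first meets starting material at full charge and falls at 0.0240 /s. Assume this pseudo-first-order loss lasts, so the exponent over 40 s is 0.960. The mean partner is then 64.3% of its charge. That gives 0.494: the reach, meaning 120 /M/s times mean partner times time.

On this clock, starting material untouched is exp(−reach), or 61.0%. The rate constant of partner with first product is 1.75 times that with starting material, so the two-step chain holds 25.2% there. That leaves 13.8% beyond first product, as bis adduct, tris adduct and isomer together, so bis adduct itself stands lower. Expect no crystals: that whole share is 0.0276 mM, less than 0.059 mM.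

Leave the feeds alone. Partner fed steadily arrives halfway through the feed on average, so north-west shares 25.0 s. Its exponent 0.600 gives a mean of 75.2% and a reach of 0.361. North-west then puts 8.26% beyond first product, less than north-east. North feeds its starting material over the same time, and south-east has north-west's feed at 20 °C. I commit to north-east on top, with no figure for bis adduct itself.

The forecast also names north-east: 3.5% south-east, 6% north-west, 9.9% north-east, 6.7% north. Its ground is that reckoning on the time integral of partner “makes the successive additions independent of the feed”.

The simulation gives north-east on top, with 3.54% south-east, 6.27% north-west, 9.99% north-east and 6.69% north.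

Set the reach against north-east: bis adduct, tris adduct and isomer stand at 12.9%, where the reckoning had 13.8%. Now charge a neighbour of north-east with 0.64 mM of partner, all else as before. Its pace of loss is unchanged, so its reach is 1.97, with 14.3% first product and 71.8% beyond it. The neighbour shows 14.4% first product and 67.8% beyond it, of which tris adduct is 45.6% and bis adduct 20.1%.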